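The data come from a simulation for an exercise; noise was put on by code.

If you follow each unit of substrate instead of its concentration, the flask becomes a fork, and the yield can be reckoned as a fraction of the charge.

| flask | substrate | gas phase | remark | time |
|---|---|---|---|---|
| Friday's | 0.077 M | 200 mM (held) | run made earlier |  |
| Thursday's | 1.3 M | 200 mM (held) | run made earlier |  |
| gamma | 0.12 M | 200 mM (held) |  | 4.0 d |
| alpha | 1.5 M | 200 mM (held) |  | 4.0 d |
| theta | 0.50 M | 200 mM (held) |  | 4.0 d |
| eta | 2.0 M | 200 mM (held) |  | 4.0 d |

| run | time / d | target / % |
|---|---|---|
| Friday's | 0.208 | 59.6 |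
| Friday's | 0.625 | 91.8 |
| Friday's | 1.04 | 94.7 |
| Friday's | 1.67 | 95.4 |
| Friday's | 2.50 | 97.0 |
| Friday's | 3.00 | 96.4 |
| Friday's | 4.00 | 99.0 |
| Thursday's | 0.625 | 62.6 |
| Thursday's | 1.25 | 66.6 |
| Thursday's | 1.67 | 65.4 |
| Thursday's | 2.50 | 62.8 |
| Thursday's | 3.00 | 62.7 |
| Thursday's | 4.00 | 64.4 |

(standard deviation of a reading: 1 percentage point)

- percentages count the substrate that a species holds: one side product counts as two
- at the start none of the gas is dissolved
- the analysis behind the earlier runs scatters by 1 percentage point, standard deviation
- on the list of suspects stand: gas phase <-> dissolved gas; dissolved gas -> decomposed reagent; substrate + dissolved gas -> target; substrate + target -> side product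

- the flasks by amount of target, in percent of the substrate charged, highest first, at 4.0 d (gamma / alpha / theta / eta)
- the same order at 5.0 h (gamma / alpha / theta / eta)
- the amount of target, in percent of the substrate charged of the flask you put first, at 4.0 d
- the amount of target, in percent of the substrate charged of the flask you put last, at 4.0 d

Friday's first reading, 59.6 % at 0.208 d, gives a pseudo-first-order constant of 4.36 d⁻¹ for the substrate, a lifetime of 0.229 d. I therefore take the four flasks as finished at 4.0 d, since that lifetime is far shorter, and Thursday's readings are level from 1.25 d on.

Now take the balance of the substrate. Each unit used either becomes target or meets a target and takes it into side product. If y is the target fraction and c the charge, the odds of the second path are a·c·y. Here a, the selectivity factor, is the side-step constant divided by the pseudo-first-order constant, taken as steady.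

Two extremes can be solved in the head. If substrate never meets target, y is 1. If target stood at its final fraction from the first moment, the odds would keep their final value throughout, and that is the other extreme. Target starts at nothing and climbs to y, and the real flask lies between the two. I therefore use half the final odds, which gives a = 2(1−y)/[c·y·(1+y)].

Thursday's level readings average 64.4 %, so I read a as 0.518 M⁻¹. Solved for y, the rule gives 94.3 % for gamma and 55.4 % for eta. The order follows the charge, and I keep that order at 5.0 h.

The forecast, “All flasks finish by 4 d”, has the same order as mine, gamma > theta > alpha > eta and gamma > theta > alpha > eta, but other end values, 95.5 % and 52 %.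

The flasks give gamma > theta > alpha > eta at 4.0 d and gamma > theta > alpha > eta at 5.0 h, with 95.2 % in gamma and 53.9 % in eta. With the side step struck out, eta stands at 100 %. Put back into the rule, these results give a of 0.435 M⁻¹ in gamma and 0.556 M⁻¹ in eta, so it is larger in eta, and Thursday's reading lies between them.

    gas phase ⇌ dissolved gas, rate k1*(csat - [dissolved gas]) (kL = 0.00120 s⁻¹)
    dissolved gas → decomposed reagent (k = 2.40 × 10⁻⁶ s⁻¹)
    substrate + dissolved gas → target (k = 2.70 × 10⁻⁴ M⁻¹ s⁻¹)
    substrate + target → side product (k = 2.30 × 10⁻⁵ M⁻¹ s⁻¹)

For a neighbour of gamma charged with 0.48 M, Thursday's a gives 81.6 %. The computed flask holds 83.2 % as target and 16.8 % as side product.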